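**Assumption:** the SMILES has no stereocentre, so the target is achiral and is made as such; 1, 4, 5, 10 and 20 are taken as catalogue compounds.

## Retrosynthetic overview

1. Target 24 ⇐ its 21-fold methyl ether 23 by one global O-demethylation. The target has no inter-ring C–C bond, so the seven diaryl ether C–O bonds are the strategic bonds.
2. Each ether bond is cut so that a hindered phenol oxygen is the nucleophile and the electron-rich aryl carbon is an aryl cation equivalent. This is an aryl(2,4,6-trimethoxyphenyl)iodonium salt made in the flask from the aryl iodide, which reverses the normal polarity of a polyalkoxyarene.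
3. 23 ⇐ 20 (ring A) + seven-ring iodide 19 ⇐ three units of the two-ring iodophenol 9 (rings B–C, D–E, F–G) + 10 (ring H). The iodine each unit of 9 brings in is the next latent cation, so chain growth needs no protecting-group steps; the risk is taken in generating the cation on 3-, 5- and 7-ring iodides.
4. 9 ⇐ 5 + benzyl-masked 2 (from 1); this single tri-ortho-substituted ether is made at the small-molecule stage.
5. No ring is constructed; all eight benzene rings are bought. Bond order: the F–G type bond (inside 9), then G–H, E–F, C–D, A–B.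

## Route

**Step 1**
Reactants: 1 2,3,4-trimethoxyphenol
Product: 2 6-iodo-2,3,4-trimethoxyphenol
Conditions: NIS (1.0 equiv), MeCN, 0 °C to rt, dark
Reagents that add atoms: N-iodosuccinimide O=C1CCC(=O)N1I
Why: Electrophilic aromatic iodination in which the free OH is the strongest director and its para position is blocked, so iodine enters the only ortho position (C6, also para to the 3-OMe).

**Step 2**
Reactants: 2 6-iodo-2,3,4-trimethoxyphenol
Product: 3 2-(benzyloxy)-1-iodo-3,4,5-trimethoxybenzene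
Conditions: BnBr, K2CO3, DMF, rt
Reagents that add atoms: benzyl bromide BrCc1ccccc1
Why: Williamson ether synthesis; the benzyl group keeps the phenol from ligating or being oxidised by the trivalent iodine centre made next and can later be removed without reducing a C–I bond.

**Step 3**
Reactants: 3 2-(benzyloxy)-1-iodo-3,4,5-trimethoxybenzene; 4 1,3,5-trimethoxybenzene (auxiliary aryl); 5 4-iodo-2,6-dimethoxyphenol
Product: 8 2-(benzyloxy)-1-(4-iodo-2,6-dimethoxyphenoxy)-3,4,5-trimethoxybenzene, via hydroxy(tosyloxy)iodane 6 (not isolated), via aryl(trimethoxyphenyl)iodonium tosylate 7 (not isolated)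
Conditions: 3 (1.2 equiv), mCPBA (1.15 equiv), TsOH·H2O, MeCN, 55 °C; 4, rt; then 5 (1.0 equiv), K2CO3, MeCN–toluene, 55 °C, one pot
Reagents that add atoms: none
Why: Metal-free O-arylation of a phenoxide by a diaryliodonium salt (ligand exchange then ligand coupling at trivalent iodine), in which the ring of 3 acts as an aryl cation equivalent, the more electron-rich 2,4,6-trimethoxyphenyl group stays on iodine, di-ortho-substituted phenoxides are tolerated and the C–I bond of 5 is inert.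

**Step 4**
Reactants: 8 2-(benzyloxy)-1-(4-iodo-2,6-dimethoxyphenoxy)-3,4,5-trimethoxybenzene
Product: 9 6-(4-iodo-2,6-dimethoxyphenoxy)-2,3,4-trimethoxyphenol
Conditions: BCl3, C6HMe5, CH2Cl2, −78 °C; then H2O
Reagents that add atoms: none
Why: Lewis-acid debenzylation with a cation scavenger cleaves the benzyl ether at −78 °C much faster than the methyl ethers and, being non-reductive, leaves the aryl iodide untouched.

**Step 5**
Reactants: 10 5-iodo-1,2,3-trimethoxybenzene; 4 1,3,5-trimethoxybenzene; 9 6-(4-iodo-2,6-dimethoxyphenoxy)-2,3,4-trimethoxyphenol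
Product: 13 1-(4-iodo-2,6-dimethoxyphenoxy)-3,4,5-trimethoxy-2-(3,4,5-trimethoxyphenoxy)benzene (rings F–G–H; iodine on ring F), via hydroxy(tosyloxy)iodane 11 (not isolated), via aryl(trimethoxyphenyl)iodonium tosylate 12 (not isolated)
Conditions: 10 (1.3 equiv), mCPBA (1.25 equiv), TsOH·H2O, MeCN, 55 °C; 4, rt; then 9 (1.0 equiv), K2CO3, MeCN–toluene, 55 °C, one pot
Reagents that add atoms: none
Why: The same diaryliodonium O-arylation, here with an unhindered, electronically neutral 3,4,5-trimethoxyphenyl cation equivalent and the hindered phenoxide of 9, whose own C–I bond is inert and becomes the next handle.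

**Step 6**
Reactants: 13 three-ring iodide (rings F–G–H); 4 1,3,5-trimethoxybenzene; 9 6-(4-iodo-2,6-dimethoxyphenoxy)-2,3,4-trimethoxyphenol
Product: 16 five-ring iodide 1-(4-iodo-2,6-dimethoxyphenoxy)-3,4,5-trimethoxy-2-{3,5-dimethoxy-4-[3,4,5-trimethoxy-2-(3,4,5-trimethoxyphenoxy)phenoxy]phenoxy}benzene (rings D–H; iodine on ring D), via hydroxy(tosyloxy)iodane 14 (not isolated), via aryl(trimethoxyphenyl)iodonium tosylate 15 (not isolated)
Conditions: 13 (1.05 equiv), mCPBA (1.0 equiv), TsOH·H2O, MeCN, 50 °C; 4, rt; then 9 (1.0 equiv), K2CO3, MeCN–toluene, 55 °C, one pot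
Reagents that add atoms: none
Why: Diaryliodonium O-arylation again; the iodine sits para to the ether oxygen of ring F with no neighbouring aryloxy group, so the trivalent iodine intermediate cannot cyclise and is trapped cleanly by 4 before the phenoxide of 9 is added.

**Step 7**
Reactants: 16 five-ring iodide (rings D–H); 4 1,3,5-trimethoxybenzene; 9 6-(4-iodo-2,6-dimethoxyphenoxy)-2,3,4-trimethoxyphenol
Product: 19 seven-ring iodide (rings B–H; 9 whose phenolic oxygen carries the aryl group of 16 at the former C–I carbon; iodine on ring B; 18 OMe), via hydroxy(tosyloxy)iodane 17 (not isolated), via aryl(trimethoxyphenyl)iodonium tosylate 18 (not isolated)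
Conditions: 16 (1.05 equiv), mCPBA (1.0 equiv), TsOH·H2O, MeCN, 50 °C; 4, rt; then 9 (1.0 equiv), K2CO3, MeCN–toluene, 55 °C, one pot
Reagents that add atoms: none
Why: Third iteration of the diaryliodonium O-arylation, with the same electronic and steric situation at the reacting centres as in step 6.

**Step 8**
Reactants: 19 seven-ring iodide (rings B–H); 4 1,3,5-trimethoxybenzene; 20 2,4,6-trimethoxyphenol
Product: 23 henicosa-O-methyl ether of the target (rings A–H; all 21 OH as OMe), via hydroxy(tosyloxy)iodane 21 (not isolated), via aryl(trimethoxyphenyl)iodonium tosylate 22 (not isolated)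
Conditions: 19 (1.0 equiv), mCPBA (0.95 equiv), TsOH·H2O, MeCN, 50 °C; 4, rt; then 20 (2 equiv), K2CO3, MeCN–toluene, 55 °C, Ar, one pot
Reagents that add atoms: none
Why: Diaryliodonium O-arylation of the di-ortho-substituted phenoxide of 20 by the ring-B aryl cation equivalent closes the last ether bond; peracid is kept sub-stoichiometric so none remains to oxidise 20.

**Step 9**
Reactants: 23 henicosa-O-methyl ether of the target
Product: 24 target CNP0206369.0
Conditions: BBr3 (60 equiv), CH2Cl2, −78 °C to rt, Ar; then H2O, 0 °C; reversed-phase purification under Ar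
Reagents that add atoms: none
Why: BBr3 ether cleavage (boron coordination, then SN2 attack of bromide on the methyl carbon) removes all 21 methyl groups, while the diaryl ether bonds have no sp3 carbon to attack and survive; no stereocentre is involved.

## Compound list

1 | 2,3,4-trimethoxyphenol | COc1ccc(O)c(OC)c1OC | starting material
2 | 6-iodo-2,3,4-trimethoxyphenol | COc1cc(I)c(O)c(OC)c1OC | intermediate
3 | 2-(benzyloxy)-1-iodo-3,4,5-trimethoxybenzene | COc1cc(I)c(OCc2ccccc2)c(OC)c1OC | intermediate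
4 | 1,3,5-trimethoxybenzene | COc1cc(OC)cc(OC)c1 | starting material
5 | 4-iodo-2,6-dimethoxyphenol | COc1cc(I)cc(OC)c1O | starting material
6 | [2-(benzyloxy)-3,4,5-trimethoxyphenyl](hydroxy)(tosyloxy)-λ3-iodane | COc1cc(I(O)OS(=O)(=O)c2ccc(C)cc2)c(OCc2ccccc2)c(OC)c1OC | intermediate
7 | [2-(benzyloxy)-3,4,5-trimethoxyphenyl](2,4,6-trimethoxyphenyl)iodonium tosylate | COc1cc([I+]c2c(OC)cc(OC)cc2OC)c(OCc2ccccc2)c(OC)c1OC.Cc1ccc(S(=O)(=O)[O-])cc1 | intermediate
8 | 2-(benzyloxy)-1-(4-iodo-2,6-dimethoxyphenoxy)-3,4,5-trimethoxybenzene | COc1cc(I)cc(OC)c1Oc1cc(OC)c(OC)c(OC)c1OCc1ccccc1 | intermediate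
9 | 6-(4-iodo-2,6-dimethoxyphenoxy)-2,3,4-trimethoxyphenol | COc1cc(I)cc(OC)c1Oc1cc(OC)c(OC)c(OC)c1O | intermediate
10 | 5-iodo-1,2,3-trimethoxybenzene | COc1cc(I)cc(OC)c1OC | starting material
11 | hydroxy(tosyloxy)(3,4,5-trimethoxyphenyl)-λ3-iodane | COc1cc(I(O)OS(=O)(=O)c2ccc(C)cc2)cc(OC)c1OC | intermediate
12 | (3,4,5-trimethoxyphenyl)(2,4,6-trimethoxyphenyl)iodonium tosylate | COc1cc([I+]c2c(OC)cc(OC)cc2OC)cc(OC)c1OC.Cc1ccc(S(=O)(=O)[O-])cc1 | intermediate
13 | 1-(4-iodo-2,6-dimethoxyphenoxy)-3,4,5-trimethoxy-2-(3,4,5-trimethoxyphenoxy)benzene (rings F–G–H) | COc1cc(I)cc(OC)c1Oc1cc(OC)c(OC)c(OC)c1Oc1cc(OC)c(OC)c(OC)c1 | intermediate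
14 | hydroxy(tosyloxy)-λ3-iodane of 13 (I(OH)OTs in place of I on ring F) | COc1cc(I(O)OS(=O)(=O)c2ccc(C)cc2)cc(OC)c1Oc1cc(OC)c(OC)c(OC)c1Oc1cc(OC)c(OC)c(OC)c1 | intermediate
15 | (2,4,6-trimethoxyphenyl)iodonium tosylate of 13 (ring F carbon on iodine) | COc1cc([I+]c2c(OC)cc(OC)cc2OC)cc(OC)c1Oc1cc(OC)c(OC)c(OC)c1Oc1cc(OC)c(OC)c(OC)c1.Cc1ccc(S(=O)(=O)[O-])cc1 | intermediate
16 | five-ring iodide, 1-(4-iodo-2,6-dimethoxyphenoxy)-3,4,5-trimethoxy-2-{3,5-dimethoxy-4-[3,4,5-trimethoxy-2-(3,4,5-trimethoxyphenoxy)phenoxy]phenoxy}benzene (rings D–H) | COc1cc(I)cc(OC)c1Oc1cc(OC)c(OC)c(OC)c1Oc1cc(OC)c(Oc2cc(OC)c(OC)c(OC)c2Oc2cc(OC)c(OC)c(OC)c2)c(OC)c1 | intermediate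
17 | hydroxy(tosyloxy)-λ3-iodane of 16 (I(OH)OTs in place of I on ring D) | COc1cc(I(O)OS(=O)(=O)c2ccc(C)cc2)cc(OC)c1Oc1cc(OC)c(OC)c(OC)c1Oc1cc(OC)c(Oc2cc(OC)c(OC)c(OC)c2Oc2cc(OC)c(OC)c(OC)c2)c(OC)c1 | intermediate
18 | (2,4,6-trimethoxyphenyl)iodonium tosylate of 16 (ring D carbon on iodine) | COc1cc([I+]c2c(OC)cc(OC)cc2OC)cc(OC)c1Oc1cc(OC)c(OC)c(OC)c1Oc1cc(OC)c(Oc2cc(OC)c(OC)c(OC)c2Oc2cc(OC)c(OC)c(OC)c2)c(OC)c1.Cc1ccc(S(=O)(=O)[O-])cc1 | intermediate
19 | seven-ring iodide (rings B–H; iodine on ring B para to the ether oxygen; 18 OMe) | COc1cc(I)cc(OC)c1Oc1cc(OC)c(OC)c(OC)c1Oc1cc(OC)c(Oc2cc(OC)c(OC)c(OC)c2Oc2cc(OC)c(Oc3cc(OC)c(OC)c(OC)c3Oc3cc(OC)c(OC)c(OC)c3)c(OC)c2)c(OC)c1 | intermediate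
20 | 2,4,6-trimethoxyphenol | COc1cc(OC)c(O)c(OC)c1 | starting material
21 | hydroxy(tosyloxy)-λ3-iodane of 19 (I(OH)OTs in place of I on ring B) | COc1cc(I(O)OS(=O)(=O)c2ccc(C)cc2)cc(OC)c1Oc1cc(OC)c(OC)c(OC)c1Oc1cc(OC)c(Oc2cc(OC)c(OC)c(OC)c2Oc2cc(OC)c(Oc3cc(OC)c(OC)c(OC)c3Oc3cc(OC)c(OC)c(OC)c3)c(OC)c2)c(OC)c1 | intermediate
22 | (2,4,6-trimethoxyphenyl)iodonium tosylate of 19 (ring B carbon on iodine) | COc1cc([I+]c2c(OC)cc(OC)cc2OC)cc(OC)c1Oc1cc(OC)c(OC)c(OC)c1Oc1cc(OC)c(Oc2cc(OC)c(OC)c(OC)c2Oc2cc(OC)c(Oc3cc(OC)c(OC)c(OC)c3Oc3cc(OC)c(OC)c(OC)c3)c(OC)c2)c(OC)c1.Cc1ccc(S(=O)(=O)[O-])cc1 | intermediate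
23 | henicosa-O-methyl ether of the target (rings A–H; 21 OMe) | COc1cc(OC)c(Oc2cc(OC)c(Oc3cc(OC)c(OC)c(OC)c3Oc3cc(OC)c(Oc4cc(OC)c(OC)c(OC)c4Oc4cc(OC)c(Oc5cc(OC)c(OC)c(OC)c5Oc5cc(OC)c(OC)c(OC)c5)c(OC)c4)c(OC)c3)c(OC)c2)c(OC)c1 | intermediate
24 | CNP0206369.0 (eight-ring polyhydroxylated oligo(aryl ether); achiral) | Oc1cc(O)c(Oc2cc(O)c(Oc3cc(O)c(O)c(O)c3Oc3cc(O)c(Oc4cc(O)c(O)c(O)c4Oc4cc(O)c(Oc5cc(O)c(O)c(O)c5Oc5cc(O)c(O)c(O)c5)c(O)c4)c(O)c3)c(O)c2)c(O)c1 | target

## Step count and risks

Total steps: 9. Longest linear sequence: 9 (1 → 2 → 3 → 8 → 9 → 13 → 16 → 19 → 23 → 24).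

**Three steps most likely to fail**

Step 3. The aryl group of 3 is itself electron-rich and ortho-substituted, so selectivity of aryl transfer against the trimethoxyphenyl auxiliary and the formation of a tri-ortho-substituted ether are both uncertain. The fallback sets out from 3 and switches to copper catalysis. 3 is coupled with commercial 4-bromo-2,6-dimethoxyphenol in an Ullmann-type reaction (CuI, picolinic acid, K3PO4, DMSO, 90 °C), where the C–I bond of 3 reacts ahead of the C–Br bond of the phenol. This gives 2-(benzyloxy)-1-(4-bromo-2,6-dimethoxyphenoxy)-3,4,5-trimethoxybenzene F1. An aromatic halogen exchange (CuI, NaI, trans-N,N'-dimethylcyclohexane-1,2-diamine, dioxane, 110 °C) then turns the bromide into the iodide, and the route is rejoined at 8.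

Step 8. The C–I bond of the seven-ring iodide 19 must be oxidised by peracid in the presence of seven electron-rich rings, and the partner 20 is the most easily oxidised phenol of the route. The fallback sets out from 19 and avoids any oxidant. 19 and 20 (3 equiv) are joined directly by a copper-catalysed Ullmann-type coupling (CuI, picolinic acid, K3PO4, DMSO, 90 °C, Ar), which suits an unhindered aryl iodide and a hindered phenol that carries no halogen. It comes back to the route at 23 and makes no compound outside the list (none F0).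

Step 9. Twenty-one demethylations on one molecule can stall at partly methylated material, and the free polyphenol is air-sensitive and hard to purify. The fallback sets out from 23 and uses a derivatise, purify, release sequence. After the BBr3 treatment the crude polyphenol is not purified but acetylated (Ac2O, pyridine, DMAP) to the henicosa-O-acetyl derivative of 24 F2. This is chromatographed on silica, where under-demethylated material separates and can be resubjected. Acid methanolysis (HCl in MeOH generated from AcCl, degassed, 40 °C, Ar) then releases the phenols, and the route is rejoined at 24.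

## Further compounds

F1 | step 3 | 2-(benzyloxy)-1-(4-bromo-2,6-dimethoxyphenoxy)-3,4,5-trimethoxybenzene | COc1cc(Br)cc(OC)c1Oc1cc(OC)c(OC)c(OC)c1OCc1ccccc1
F0 | step 8 | none | none
F2 | step 9 | henicosa-O-acetyl derivative of 24 (all 21 OH as OAc) | CC(=O)Oc1cc(OC(C)=O)c(Oc2cc(OC(C)=O)c(Oc3cc(OC(C)=O)c(OC(C)=O)c(OC(C)=O)c3Oc3cc(OC(C)=O)c(Oc4cc(OC(C)=O)c(OC(C)=O)c(OC(C)=O)c4Oc4cc(OC(C)=O)c(Oc5cc(OC(C)=O)c(OC(C)=O)c(OC(C)=O)c5Oc5cc(OC(C)=O)c(OC(C)=O)c(OC(C)=O)c5)c(OC(C)=O)c4)c(OC(C)=O)c3)c(OC(C)=O)c2)c(OC(C)=O)c1
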